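**Plan**

1. Retrosynthesis: the two silyl ethers go last. The C2–C3 bond of the pyranone ring (ring C) is cut in the sense of a retro Petasis–Ferrier rearrangement, giving an isomeric, racemic 2-aryl-4-methylidene-4H-1,3-benzodioxine. Its exocyclic C=CH2 is cut back to a benzodioxin-4-one, and the two acetal C–O bonds to a ring A salicylic acid and a ring B aldehyde.
2. Enabling feature: C2 carries O1 and the electron-rich 4-oxygenated ring B, so it can be an oxocarbenium carbon. C3 is the enol carbon of the C4 ketone, and the C4 oxygen can be parked on C2 as a second acetal oxygen. The flavanone and the enol acetal are therefore isomers.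
3. Forward, fragments: ring B aldehyde 7 from 4-bromophenol (double ortho-prenylation, silylation, formylation). Ring A acid 15 from methyl 2,4-dihydroxybenzoate (O-1,1-dimethylallylation, Claisen shift to C3, saponification, silylation).
4. Forward, union: the fragments are joined as a temporary dioxinone ring (step 8) and methylenated (step 9). Ring C then arises by the rearrangement (step 10), and desilylation gives the target.
5. Stereochemistry: the single stereocentre (C2, S) is set in step 10. A chiral acid anion controls the face of a planar oxocarbenium ion into which both enantiomers of the racemic acetal ionize (enantioconvergent).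

Key step: step 10

Assumption 1: the sense of induction of the chiral acid in step 10 cannot be derived with certainty; the catalyst is to be used as the enantiomer that delivers the drawn configuration in a trial run.
Assumption 2: tert-butyl 2-methylbut-3-en-2-yl carbonate (9) is taken as a purchasable reagent.

**Route**

Step 1
Reactants: 1 4-bromophenol; 2 1-bromo-3-methylbut-2-ene (prenyl bromide)
Product: 4 4-bromo-2,6-bis(3-methylbut-2-en-1-yl)phenol, via 4-bromo-2-(3-methylbut-2-en-1-yl)phenol 3 (not isolated)
Conditions: NaH (2.2 equiv), 2 (2.2 equiv), toluene, 0 °C → rt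
Reagents that add atoms: none
Why: in toluene the sodium phenoxide reacts as a tight ion pair, so alkylation by the primary allylic bromide should go to the ortho carbons and not to oxygen (ortho C-alkylation of a phenoxide, SN2), twice, since the para position is blocked by bromine.

Step 2
Reactants: 4 4-bromo-2,6-bis(3-methylbut-2-en-1-yl)phenol
Product: 5 [4-bromo-2,6-bis(3-methylbut-2-en-1-yl)phenoxy](tert-butyl)dimethylsilane
Conditions: TBSCl, imidazole, DMF, 40 °C
Reagents that add atoms: tert-butyldimethylsilyl chloride, CC(C)(C)[Si](C)(C)Cl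
Why: imidazole-mediated silylation of a phenol is routine and should tolerate the two ortho substituents on gentle warming; the TBS ether is the only protecting group of ring B and survives every later step up to the last.

Step 3
Reactants: 5 [4-bromo-2,6-bis(3-methylbut-2-en-1-yl)phenoxy](tert-butyl)dimethylsilane
Product: 7 4-[(tert-butyldimethylsilyl)oxy]-3,5-bis(3-methylbut-2-en-1-yl)benzaldehyde, via aryllithium 6 (not isolated)
Conditions: n-BuLi, THF, −78 °C; DMF, −78 → 0 °C; aq. NH4Cl
Reagents that add atoms: N,N-dimethylformamide, CN(C)C=O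
Why: bromine–lithium exchange at −78 °C is faster than deprotonation of the benzylic-allylic CH2 groups, and the aryllithium is formylated by DMF (Bouveault formylation); the silyl ether sits para to the lithium and cannot migrate.

Step 4
Reactants: 8 methyl 2,4-dihydroxybenzoate; 9 tert-butyl 2-methylbut-3-en-2-yl carbonate
Product: 10 methyl 2-hydroxy-4-[(2-methylbut-3-en-2-yl)oxy]benzoate
Conditions: Pd(PPh3)4 (2 mol %), 4 Å MS, THF, 0 °C → rt
Reagents that add atoms: none
Why: zerovalent palladium ionizes the tertiary allylic carbonate with loss of CO2, and the more acidic, non-chelated 4-OH attacks the more substituted allyl terminus under kinetic control (Tsuji–Trost O-allylation), while the 2-OH stays locked in its hydrogen bond to the ester.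

Step 5
Reactants: 10 methyl 2-hydroxy-4-[(2-methylbut-3-en-2-yl)oxy]benzoate
Product: 12 methyl 2,4-dihydroxy-3-(3-methylbut-2-en-1-yl)benzoate, via ortho-dienone 11 (not isolated)
Conditions: o-xylene, 130 °C
Reagents that add atoms: none
Why: the aromatic Claisen rearrangement turns the 1,1-dimethylallyl ether into a linear prenyl group on an ortho carbon, and C3 should be preferred over C5 because the chelated salicylate fixes the higher double-bond character in the C3–C4 bond; the dienone then enolizes.

Step 6
Reactants: 12 methyl 2,4-dihydroxy-3-(3-methylbut-2-en-1-yl)benzoate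
Product: 13 2,4-dihydroxy-3-(3-methylbut-2-en-1-yl)benzoic acid
Conditions: NaOH (aq., 2 M), MeOH, 60 °C, argon; cold 1 M HCl to pH 3
Reagents that add atoms: sodium hydroxide, [Na+].[OH-]
Why: ester saponification by acyl–oxygen cleavage; the prenyl group is inert to base, and cold, brief acidification should avoid decarboxylation of the resorcylic acid and chroman formation.

Step 7
Reactants: 13 2,4-dihydroxy-3-(3-methylbut-2-en-1-yl)benzoic acid
Product: 15 4-[(tert-butyldimethylsilyl)oxy]-2-hydroxy-3-(3-methylbut-2-en-1-yl)benzoic acid, via silyl ester 14 (not isolated)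
Conditions: TBSCl (2.2 equiv), imidazole, DMF, rt; then AcOH/THF/H2O, rt
Reagents that add atoms: tert-butyldimethylsilyl chloride, CC(C)(C)[Si](C)(C)Cl
Why: silylation should take the carboxyl group and the free 4-OH but not the hydrogen-bonded, doubly flanked 2-OH, and the silyl ester is then hydrolysed selectively because silyl esters are far more labile than aryl silyl ethers.

Step 8
Reactants: 15 4-[(tert-butyldimethylsilyl)oxy]-2-hydroxy-3-(3-methylbut-2-en-1-yl)benzoic acid; 7 4-[(tert-butyldimethylsilyl)oxy]-3,5-bis(3-methylbut-2-en-1-yl)benzaldehyde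
Product: 17 rac-7-[(tert-butyldimethylsilyl)oxy]-2-{4-[(tert-butyldimethylsilyl)oxy]-3,5-bis(3-methylbut-2-en-1-yl)phenyl}-8-(3-methylbut-2-en-1-yl)-4H-1,3-benzodioxin-4-one, via bis(trimethylsilyl) derivative 16 (not isolated)
Conditions: HMDS, THF, rt, evaporate; 7, TMSOTf (0.2 equiv), 2,6-di-tert-butyl-4-methylpyridine (0.3 equiv), CH2Cl2, −78 °C; pyridine quench
Reagents that add atoms: hexamethyldisilazane, C[Si](C)(C)N[Si](C)(C)C (its silicon is carried only by intermediate 16 and does not remain in 17)
Why: TMSOTf-catalysed condensation of a bis-silylated hydroxy acid with an aldehyde (the silyl-transfer acetalization used to make the dioxanones of Petasis–Ferrier sequences) should close the six-membered acylal with loss of hexamethyldisiloxane at −78 °C, where the aryl silyl ethers and prenyl groups are inert; the acetal centre forms as a racemate, which does not matter because step 10 erases it.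

Step 9
Reactants: 17 the racemic benzodioxin-4-one
Product: 18 rac-7-[(tert-butyldimethylsilyl)oxy]-2-{4-[(tert-butyldimethylsilyl)oxy]-3,5-bis(3-methylbut-2-en-1-yl)phenyl}-4-methylidene-8-(3-methylbut-2-en-1-yl)-4H-1,3-benzodioxine
Conditions: Cp2TiMe2 (2.5 equiv), toluene/THF, 65 °C, dark; filtration through basic alumina
Reagents that add atoms: bis(cyclopentadienyl)dimethyltitanium, C[Ti+2]C.c1cc[cH-]c1.c1cc[cH-]c1
Why: Petasis methylenation: on heating, Cp2TiMe2 gives the titanium methylidene, which converts the lactone carbonyl into the exocyclic enol ether by cycloaddition and cycloreversion; the reagent is not acidic, so the enol acetal, silyl ethers and trisubstituted alkenes should survive.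

Step 10
Reactants: 18 the racemic 4-methylidene-4H-1,3-benzodioxine
Product: 20 (2S)-7-[(tert-butyldimethylsilyl)oxy]-2-{4-[(tert-butyldimethylsilyl)oxy]-3,5-bis(3-methylbut-2-en-1-yl)phenyl}-8-(3-methylbut-2-en-1-yl)-2,3-dihydro-4H-chromen-4-one, via enol oxocarbenium ion pair 19 (not isolated)
Conditions: 3,3'-bis(2,4,6-triisopropylphenyl)-1,1'-binaphthyl-2,2'-diyl N-triflylphosphoramide (5 mol %, its enantiomer chosen for (2S)-20), 4 Å MS, toluene, −60 → −30 °C; Et3N quench at low temperature
Reagents that add atoms: none
Why: Proposed new method: the strong chiral acid protonates the enol-ether oxygen of racemic 18 and the bond from the acetal carbon to that oxygen ionizes (the cation is stabilized by the ring oxygen and the 4-silyloxyaryl group), which erases the acetal stereocentre and gives the tethered enol/aryloxycarbenium ion 19, held by the chiral phosphoramidate anion through a hydrogen bond to the enol OH and by ion pairing; the enol carbon then adds to the oxocarbenium carbon and the acid is released from the ketone. The closest known reactions are the Petasis–Ferrier rearrangement of 4-methylene-1,3-dioxanes to tetrahydropyran-4-ones with Me2AlCl and the chiral phosphoric acid catalysed aza-Petasis–Ferrier rearrangement of racemic hemiaminal vinyl ethers; an enantioselective all-oxygen version on a benzodioxine has not been shown. The pyranone ring closes in a 6-(enolendo)-endo-trig mode while the dioxine ring opens. The new stereocentre is under catalyst control: the anion shields one face of the planar oxocarbenium ion, so both enantiomers of 18 should converge on the (2S) product. The step needs enantioface selectivity and chemoselectivity for C–C bond formation over return to the acetal, hydrolysis and Prins attack by the neighbouring prenyl alkene; return is degenerate and C–C bond formation irreversible, the tethered enol is far more nucleophilic than a trisubstituted alkene, and the sieves exclude water.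

Step 11
Reactants: 20 the (2S)-bis-silyl flavanone
Product: 21 sophoranone, (2S)-7-hydroxy-2-[4-hydroxy-3,5-bis(3-methylbut-2-en-1-yl)phenyl]-8-(3-methylbut-2-en-1-yl)-2,3-dihydro-4H-chromen-4-one
Conditions: Bu4NF (2.5 equiv), AcOH (3 equiv), THF, 0 °C
Reagents that add atoms: none
Why: fluoride cleaves both aryl silyl ethers, and the acetic acid buffer keeps the phenols protonated, so neither phenoxide-triggered ring opening to the chalcone (loss of the C2 configuration) nor cyclization of the ortho-prenylphenols should occur.

**Compound list**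

1 | 4-bromophenol | Oc1ccc(Br)cc1 | starting material
2 | 1-bromo-3-methylbut-2-ene (prenyl bromide) | CC(C)=CCBr | starting material
3 | 4-bromo-2-(3-methylbut-2-en-1-yl)phenol | CC(C)=CCc1cc(Br)ccc1O | intermediate (not isolated)
4 | 4-bromo-2,6-bis(3-methylbut-2-en-1-yl)phenol | CC(C)=CCc1cc(Br)cc(CC=C(C)C)c1O | intermediate
5 | [4-bromo-2,6-bis(3-methylbut-2-en-1-yl)phenoxy](tert-butyl)dimethylsilane | CC(C)=CCc1cc(Br)cc(CC=C(C)C)c1O[Si](C)(C)C(C)(C)C | intermediate
6 | {4-[(tert-butyldimethylsilyl)oxy]-3,5-bis(3-methylbut-2-en-1-yl)phenyl}lithium | CC(C)=CCc1cc([Li])cc(CC=C(C)C)c1O[Si](C)(C)C(C)(C)C | intermediate (not isolated)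
7 | 4-[(tert-butyldimethylsilyl)oxy]-3,5-bis(3-methylbut-2-en-1-yl)benzaldehyde | CC(C)=CCc1cc(C=O)cc(CC=C(C)C)c1O[Si](C)(C)C(C)(C)C | intermediate
8 | methyl 2,4-dihydroxybenzoate | COC(=O)c1ccc(O)cc1O | starting material
9 | tert-butyl 2-methylbut-3-en-2-yl carbonate | CC(C)(C)OC(=O)OC(C)(C)C=C | starting material
10 | methyl 2-hydroxy-4-[(2-methylbut-3-en-2-yl)oxy]benzoate | COC(=O)c1ccc(OC(C)(C)C=C)cc1O | intermediate
11 | methyl 2-hydroxy-3-(3-methylbut-2-en-1-yl)-4-oxocyclohexa-1,5-diene-1-carboxylate (ortho-dienone, racemic) | COC(=O)C1=C(O)C(CC=C(C)C)C(=O)C=C1 | intermediate (not isolated)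
12 | methyl 2,4-dihydroxy-3-(3-methylbut-2-en-1-yl)benzoate | COC(=O)c1ccc(O)c(CC=C(C)C)c1O | intermediate
13 | 2,4-dihydroxy-3-(3-methylbut-2-en-1-yl)benzoic acid | OC(=O)c1ccc(O)c(CC=C(C)C)c1O | intermediate
14 | tert-butyldimethylsilyl 4-[(tert-butyldimethylsilyl)oxy]-2-hydroxy-3-(3-methylbut-2-en-1-yl)benzoate | CC(C)=CCc1c(O)c(C(=O)O[Si](C)(C)C(C)(C)C)ccc1O[Si](C)(C)C(C)(C)C | intermediate (not isolated)
15 | 4-[(tert-butyldimethylsilyl)oxy]-2-hydroxy-3-(3-methylbut-2-en-1-yl)benzoic acid | CC(C)=CCc1c(O)c(C(=O)O)ccc1O[Si](C)(C)C(C)(C)C | intermediate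
16 | trimethylsilyl 4-[(tert-butyldimethylsilyl)oxy]-3-(3-methylbut-2-en-1-yl)-2-[(trimethylsilyl)oxy]benzoate | CC(C)=CCc1c(O[Si](C)(C)C)c(C(=O)O[Si](C)(C)C)ccc1O[Si](C)(C)C(C)(C)C | intermediate (not isolated)
17 | rac-7-[(tert-butyldimethylsilyl)oxy]-2-{4-[(tert-butyldimethylsilyl)oxy]-3,5-bis(3-methylbut-2-en-1-yl)phenyl}-8-(3-methylbut-2-en-1-yl)-4H-1,3-benzodioxin-4-one | O=C1OC(c2cc(CC=C(C)C)c(O[Si](C)(C)C(C)(C)C)c(CC=C(C)C)c2)Oc2c1ccc(O[Si](C)(C)C(C)(C)C)c2CC=C(C)C | intermediate
18 | rac-7-[(tert-butyldimethylsilyl)oxy]-2-{4-[(tert-butyldimethylsilyl)oxy]-3,5-bis(3-methylbut-2-en-1-yl)phenyl}-4-methylidene-8-(3-methylbut-2-en-1-yl)-4H-1,3-benzodioxine | C=C1OC(c2cc(CC=C(C)C)c(O[Si](C)(C)C(C)(C)C)c(CC=C(C)C)c2)Oc2c1ccc(O[Si](C)(C)C(C)(C)C)c2CC=C(C)C | intermediate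
19 | enol/aryloxycarbenium cation (paired with the chiral phosphoramidate anion of the catalyst) | C=C(O)c1ccc(O[Si](C)(C)C(C)(C)C)c(CC=C(C)C)c1[O+]=Cc1cc(CC=C(C)C)c(O[Si](C)(C)C(C)(C)C)c(CC=C(C)C)c1 | intermediate (not isolated)
20 | (2S)-7-[(tert-butyldimethylsilyl)oxy]-2-{4-[(tert-butyldimethylsilyl)oxy]-3,5-bis(3-methylbut-2-en-1-yl)phenyl}-8-(3-methylbut-2-en-1-yl)-2,3-dihydro-4H-chromen-4-one | CC(C)=CCc1cc([C@@H]2CC(=O)c3ccc(O[Si](C)(C)C(C)(C)C)c(CC=C(C)C)c3O2)cc(CC=C(C)C)c1O[Si](C)(C)C(C)(C)C | intermediate
21 | sophoranone, (2S)-7-hydroxy-2-[4-hydroxy-3,5-bis(3-methylbut-2-en-1-yl)phenyl]-8-(3-methylbut-2-en-1-yl)-2,3-dihydro-4H-chromen-4-one | CC(C)=CCc1cc([C@@H]2CC(=O)c3ccc(O)c(CC=C(C)C)c3O2)cc(CC=C(C)C)c1O | target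

**Step count and risks**

Total step count: 11. Longest linear sequence: 8 steps (steps 4 to 11, from compound 8).

Steps most likely to fail:

Step 10 (the step labelled as a proposed new method). What may go wrong: insufficient facial discrimination within the ion pair, protonation at the enol-ether carbon followed by hydrolysis, acid-induced reactions of the prenyl alkenes, or partial racemization by re-ionization of the product at C2. The fallback uses known chemistry and sets out from 18. The classical Lewis-acid Petasis–Ferrier rearrangement (Me2AlCl, CH2Cl2, −78 °C) should give the racemic bis-silyl flavanone F1. This is then resolved kinetically by asymmetric transfer hydrogenation (RuCl(p-cymene)[(R,R)-TsDPEN] as catalyst, HCO2H/Et3N, EtOAc, rt, run to about half conversion). This should reduce the (2R)-ketone to the cis-flavan-4-ol, (2R,4R)-7-[(tert-butyldimethylsilyl)oxy]-2-{4-[(tert-butyldimethylsilyl)oxy]-3,5-bis(3-methylbut-2-en-1-yl)phenyl}-8-(3-methylbut-2-en-1-yl)chroman-4-ol F2, which is removed by chromatography, and leave the (2S)-ketone. The route is rejoined at 20.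

Step 8. What may go wrong: failure of the weakly nucleophilic silylated phenol oxygen to close onto the acyloxycarbenium ion, or loss of an aryl silyl ether under the Lewis acid. The fallback sets out from 7 and 15 and replaces the silyl-transfer condensation by a transacetalization. Aldehyde 7 is first converted with HC(OMe)3 and catalytic PPTS in MeOH into 4-[(tert-butyldimethylsilyl)oxy]-3,5-bis(3-methylbut-2-en-1-yl)benzaldehyde dimethyl acetal F3. This is exchanged with acid 15 (PPTS, toluene, 5 Å MS to take up methanol, 60 °C) under thermodynamic control. The route is rejoined at 17.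

Step 1. What may go wrong: competing O-alkylation, incomplete second alkylation, and cyclization of the ortho-prenylphenol to a chroman. The fallback sets out from 1 and builds each prenyl group by etherification and sigmatropic shift. Pd(PPh3)4-catalysed O-alkylation with carbonate 9 should give 4-bromophenyl 2-methylbut-3-en-2-yl ether F4. Thermal Claisen rearrangement (o-xylene, 130 °C) gives phenol 3, here isolated. A second O-alkylation with 9 gives 4-bromo-2-(3-methylbut-2-en-1-yl)phenyl 2-methylbut-3-en-2-yl ether F5. A second Claisen rearrangement to the only free ortho position rejoins the route at 4.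

Further compounds
F1 | step 10 | rac-7-[(tert-butyldimethylsilyl)oxy]-2-{4-[(tert-butyldimethylsilyl)oxy]-3,5-bis(3-methylbut-2-en-1-yl)phenyl}-8-(3-methylbut-2-en-1-yl)-2,3-dihydro-4H-chromen-4-one | CC(C)=CCc1cc(C2CC(=O)c3ccc(O[Si](C)(C)C(C)(C)C)c(CC=C(C)C)c3O2)cc(CC=C(C)C)c1O[Si](C)(C)C(C)(C)C
F2 | step 10 | (2R,4R)-7-[(tert-butyldimethylsilyl)oxy]-2-{4-[(tert-butyldimethylsilyl)oxy]-3,5-bis(3-methylbut-2-en-1-yl)phenyl}-8-(3-methylbut-2-en-1-yl)chroman-4-ol | O[C@@H]1C[C@H](c2cc(CC=C(C)C)c(O[Si](C)(C)C(C)(C)C)c(CC=C(C)C)c2)Oc2c(CC=C(C)C)c(O[Si](C)(C)C(C)(C)C)ccc21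
F3 | step 8 | 4-[(tert-butyldimethylsilyl)oxy]-3,5-bis(3-methylbut-2-en-1-yl)benzaldehyde dimethyl acetal | COC(OC)c1cc(CC=C(C)C)c(O[Si](C)(C)C(C)(C)C)c(CC=C(C)C)c1
F4 | step 1 | 4-bromophenyl 2-methylbut-3-en-2-yl ether | C=CC(C)(C)Oc1ccc(Br)cc1
F5 | step 1 | 4-bromo-2-(3-methylbut-2-en-1-yl)phenyl 2-methylbut-3-en-2-yl ether | C=CC(C)(C)Oc1ccc(Br)cc1CC=C(C)C
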